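**Plan**

1. Locants (elemanolide numbering): carbocycle C5–C10 = ring B (C10 quaternary, with the C14 methyl and the C1–C2 oxirane); C5 carries C4(=C15H2)–C3HO; C6 carries OH; C9 carries the angelate; lactone ring A = C7–C11(=C13H2)–C12(=O)–O–C8.
2. Late cuts: C4=C15 (Mannich methylenation of a C3 aldehyde held as an O6–C3 lactol), C12=O (lactol oxidation), the angelate C–O bond, and the oxirane C2–O bond (from a C1/C2 chlorohydrin).
3. Core cut: C7–C11 and C5–C6 together, back to an open chain in which O8 carries a 2-iodoallyl mixed acetal (C12, C11, C13), C6=C7 is an alkenylboronate and C4=C5 an enoate.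
4. Enabling feature: C11 lies 1,5 to C7 through C12–O–C8, and C6 lies 1,6 to C5 through C7–C8–C9–C10, so a C11 vinyl radical closes ring A at C7 and the C6 radical it leaves closes ring B at C5 in one chain.
5. Forward order: 2-deoxy-D-ribose (its C1–C5 become C5, C10, C9, C8, C7) → lactone → quaternary C10 and C1 chlorohydrin → ring-opening olefination, acetal tether, C6=C7 boronate → cascade (ring A, then ring B) → C6 correction → end game.
6. Stereochemistry: C8 and C9 from the sugar; C10 by methylation anti to O9; C1 by CBS reduction; C7 and C5 in the cascade; C6 by hydride delivery to a C6 ketone on the face away from the axial C10 methyl.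

Key step: step 13

Assumption: the target is taken as the open C6-hydroxy C3-aldehyde that is drawn (not its cyclic hemiacetal); acetal and lactol carbons (C12, C3, and C5 in 10) are carried as epimer mixtures and written without descriptor.

**Route**

Step 1
Reactants: 1 2-deoxy-D-ribose
Product: 2 2-deoxy-D-ribono-1,4-lactone
Conditions: Br2, H2O, rt; concentrate
Reagents that add atoms: none
Why: Bromine-water oxidation of the aldose hemiacetal gives the aldono-1,4-lactone without touching sugar C3 and C4, which become C9 and C8.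

Step 2
Reactants: 2 2-deoxy-D-ribono-1,4-lactone
Product: 4 3-O-TBS-5-O-TES lactone, via 5-O-triethylsilyl lactone 3 (not isolated)
Conditions: Et3SiCl (1.05 equiv), imidazole, DMF, −30 °C; then t-BuMe2SiCl, rt
Reagents that add atoms: chlorotriethylsilane CC[Si](Cl)(CC)CC; tert-butyldimethylsilyl chloride CC(C)(C)[Si](C)(C)Cl
Why: Sequential silyl ether formation, the primary C7 hydroxyl reacting first on steric grounds, gives a primary TES ether (oxidised directly in step 11) and a robust TBS ether on O9.

Step 3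
Reactants: 4 3-O-TBS-5-O-TES lactone
Product: 5 2-acetyl lactone (C10 epimers, keto/enol)
Conditions: LiN(SiMe3)2, THF, −78 °C; MeC(O)N(OMe)Me, −78 → −40 °C; aq. NH4Cl
Reagents that add atoms: N-methoxy-N-methylacetamide CC(=O)N(C)OC
Why: Claisen-type C-acylation of the lactone lithium enolate by a Weinreb amide, whose stable tetrahedral adduct stops at mono-acylation; the new C10 centre is labile and is fixed in step 4.

Step 4
Reactants: 5 2-acetyl lactone
Product: 6 2-acetyl-2-methyl lactone
Conditions: MeI, K2CO3, acetone, 0 °C → rt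
Reagents that add atoms: iodomethane CI
Why: C-alkylation of the β-keto lactone enolate, methyl iodide approaching the planar enolate anti to the adjacent O9 silyl ether, so the C10 methyl ends trans and the acyl branch (future C1) cis to O9.

Step 5
Reactants: 6 2-acetyl-2-methyl lactone
Product: 7 chloromethyl ketone
Conditions: LiN(SiMe3)2, THF, −78 °C; N-chlorosuccinimide, −78 °C; aq. NH4Cl
Reagents that add atoms: N-chlorosuccinimide O=C1CCC(=O)N1Cl
Why: Electrophilic α-chlorination of the kinetic lithium enolate of the methyl ketone, the only enolisable position now that C10 is quaternary.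

Step 6
Reactants: 7 chloromethyl ketone
Product: 8 (R)-chlorohydrin
Conditions: (R)-2-methyl-CBS-oxazaborolidine (20 mol %), BH3·SMe2, THF, −20 °C; MeOH
Reagents that add atoms: none
Why: CBS (oxazaborolidine–borane) reduction, with reagent-controlled hydride delivery that treats the quaternary C10 as the large and CH2Cl as the small substituent, sets C1 as R.

Step 7
Reactants: 8 (R)-chlorohydrin
Product: 9 chlorohydrin TBS ether
Conditions: t-BuMe2SiOTf, 2,6-lutidine, CH2Cl2, −78 → 0 °C
Reagents that add atoms: tert-butyldimethylsilyl triflate CC(C)(C)[Si](C)(C)OS(=O)(=O)C(F)(F)F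
Why: Silyl triflate silylation of the hindered secondary alcohol keeps the chlorohydrin latent until step 18.

Step 8
Reactants: 9 chlorohydrin TBS ether
Product: 10 lactol
Conditions: i-Bu2AlH (1.2 equiv), CH2Cl2, −78 °C; aq. potassium sodium tartrate
Reagents that add atoms: none
Why: Low-temperature i-Bu2AlH half-reduction of the lactone stops at the aluminium hemiacetal and gives the lactol.

Step 9
Reactants: 10 lactol
Product: 11 E-enoate with free C8 hydroxyl
Conditions: Ph3P=CHCO2Me, toluene, 90 °C
Reagents that add atoms: methyl (triphenylphosphoranylidene)acetate COC(=O)C=P(c1ccccc1)(c1ccccc1)c1ccccc1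
Why: Wittig olefination of the ring-opened hydroxy aldehyde form of the lactol with a stabilised ylide gives the E-enoate (radical acceptor at C5) and liberates only the C8 hydroxyl.

Step 10
Reactants: 11 E-enoate alcohol
Product: 12 2-iodoallyl mixed acetal
Conditions: methoxyallene, N-iodosuccinimide, CH2Cl2, −40 → −10 °C
Reagents that add atoms: methoxyallene COC=C=C; N-iodosuccinimide O=C1CCC(=O)N1I
Why: Iodo-alkoxylation of an alkoxyallene (haloacetalisation), iodonium adding to the central allene carbon and the C8 hydroxyl capturing the oxocarbenium ion, installs the C11–I radical precursor with C12 at the acetal oxidation level.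

Step 11
Reactants: 12 2-iodoallyl mixed acetal
Product: 13 C7 aldehyde
Conditions: (COCl)2, DMSO, CH2Cl2, −78 → −40 °C; Et3N, −78 → 0 °C
Reagents that add atoms: none
Why: Swern oxidation applied directly to the primary TES ether, which is cleaved and oxidised under these conditions while the secondary TBS ethers and the acetal persist.

Step 12
Reactants: 13 C7 aldehyde
Product: 14 E-alkenylboronate (cascade precursor)
Conditions: Cl2CHBpin, CrCl2, LiI, THF, rt
Reagents that add atoms: 2-(dichloromethyl)-4,4,5,5-tetramethyl-1,3,2-dioxaborolane CC1(C)OB(C(Cl)Cl)OC1(C)C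
Why: Takai–Utimoto chromium-mediated boryl-olefination gives the E-alkenylboronate under non-basic conditions, so the α-oxygenated C8 centre is not epimerised.

Step 13
Reactants: 14 E-alkenylboronate
Product: 15 bicyclic boronate (rings A and B closed; C6 boronate equatorial)
Conditions: Bu3SnH (1.3 equiv, syringe pump), AIBN (cat.), benzene (5 mM), 80 °C
Reagents that add atoms: none
Why: Bu3Sn• abstracts iodine from the vinyl iodide; the C11 σ-vinyl radical adds to C7 of the alkenylboronate, the α-boryl C6 radical so formed adds to C5 of the enoate, and the α-ester C4 radical takes hydrogen from Bu3SnH to carry the chain. The closest known reaction type is the tin hydride cyclisation of 2-haloallyl mixed acetals (Ueno–Stork type) run as a tandem cyclisation. Ring A closes 5-exo-trig by forming C7–C11 and ring B closes 6-exo-trig by forming C5–C6. C7 is set in a chair-like 5-exo transition state with the bulky C9 branch on C8 pseudo-equatorial, which places C6 trans to C9 (trans ring fusion); C5 is set in a chair-like 6-exo transition state locked by the trans-fused ring A, the enoate arm going equatorial because the axial site is blocked by the axial O9 silyl ether; the C6 boronate should go equatorial, which is irrelevant because C6 later passes through a ketone. The step needs chemoselective initiation (C(sp2)–I is abstracted far faster than C–Cl), exo regiochemistry (secured by attack β to boron and β to the ester) and ring closure ahead of reduction (secured by high dilution and slow hydride addition).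

Step 14
Reactants: 15 bicyclic boronate
Product: 16 C6 alcohol (6-epi)
Conditions: 30% H2O2, NaHCO3, THF/H2O, 0 °C → rt
Reagents that add atoms: hydrogen peroxide OO
Why: Oxidation of the secondary alkylboronate by 1,2-migration from boron to oxygen (retention) gives the C6 alcohol, whose configuration is of no consequence.

Step 15
Reactants: 16 C6 alcohol
Product: 17 C6 ketone
Conditions: Dess–Martin periodinane, NaHCO3, CH2Cl2, 0 °C → rt
Reagents that add atoms: none
Why: Dess–Martin oxidation under buffered, non-enolising conditions gives the C6 ketone without epimerising C5 or C7.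

Step 16
Reactants: 17 C6 ketone
Product: 18 tricyclic γ-lactone (O6–C3)
Conditions: LiBH(s-Bu)3 (1.1 equiv), THF, −78 °C → rt; H2O
Reagents that add atoms: none
Why: Ketone reduction by a bulky trialkylborohydride from the equatorial direction, the axial trajectory being blocked by the syn-axial C10 methyl, gives the axial C6 alkoxide on the face of that methyl (sets C6), which lactonises onto the cis CH2CO2Me arm on C5.

Step 17
Reactants: 18 tricyclic γ-lactone
Product: 20 bis(methyl acetal), via C3 lactol 19 (not isolated)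
Conditions: i-Bu2AlH, CH2Cl2, −78 °C; aq. potassium sodium tartrate; then MeOH, PPTS, rt
Reagents that add atoms: methanol CO
Why: i-Bu2AlH half-reduction of the γ-lactone and acid-catalysed acetalisation of the lactol with methanol lock O6 and the future C3 aldehyde in one saturated methyl acetal ring.

Step 18
Reactants: 20 bis(methyl acetal)
Product: 22 epoxy alcohol, via chlorohydrin diol 21 (not isolated)
Conditions: Bu4NF, THF, 0 → 45 °C
Reagents that add atoms: none
Why: Fluoride desilylation followed by intramolecular Williamson closure (3-exo-tet) of the C1 alkoxide onto C2–Cl gives the oxirane with C1 untouched and leaves the C9 hydroxyl as the only free OH.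

Step 19
Reactants: 22 epoxy alcohol
Product: 23 C9 angelate
Conditions: angelic acid, 2,4,6-Cl3C6H2COCl, Et3N, toluene, rt; then 22, DMAP, 80 °C
Reagents that add atoms: angelic acid C/C=C(/C)C(=O)O
Why: Yamaguchi esterification through the mixed anhydride acylates the hindered C9 hydroxyl, the only free one, with retention of the Z enoate geometry.

Step 20
Reactants: 23 C9 angelate
Product: 24 bis-lactol
Conditions: PPTS (cat.), acetone/H2O 4:1, 35 °C
Reagents that add atoms: water O
Why: Mild acid-catalysed hydrolysis of the two 2-methoxyoxolane acetals, which should be much faster than oxirane opening at this acidity, gives the bis-lactol.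

Step 21
Reactants: 24 bis-lactol
Product: 25 α-methylene lactone with C3 lactol
Conditions: MnO2 (activated), CH2Cl2, rt
Reagents that add atoms: none
Why: MnO2 oxidises the allylic (3-methylene) lactol at C12 chemoselectively over the saturated C3 lactol and gives the α-methylene-γ-lactone.

Step 22
Reactants: 25 α-methylene lactone with C3 lactol
Product: 27 CNP0130022.2, via Mannich base 26 (not isolated)
Conditions: CH2=NMe2+ I−, Et3N, CH2Cl2, rt
Reagents that add atoms: dimethylmethyleneiminium iodide C=[N+](C)C.[I-]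
Why: Mannich reaction of the open hydroxy aldehyde tautomer of the C3 lactol with the iminium salt and β-elimination of dimethylamine installs the C4=C15 methylene, which conjugates the aldehyde and leaves the C6 hydroxyl free.

**Compound list**

1 | 2-deoxy-D-ribose, (3S,4R)-3,4,5-trihydroxypentanal, drawn open-chain | O=CC[C@H](O)[C@H](O)CO | starting material
2 | 2-deoxy-D-ribono-1,4-lactone, (4S,5R)-4-hydroxy-5-(hydroxymethyl)oxolan-2-one | O=C1C[C@H](O)[C@@H](CO)O1 | intermediate
3 | 5-O-triethylsilyl-2-deoxy-D-ribono-1,4-lactone | O=C1C[C@H](O)[C@@H](CO[Si](CC)(CC)CC)O1 | intermediate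
4 | 3-O-tert-butyldimethylsilyl-5-O-triethylsilyl-2-deoxy-D-ribono-1,4-lactone | O=C1C[C@H](O[Si](C)(C)C(C)(C)C)[C@@H](CO[Si](CC)(CC)CC)O1 | intermediate
5 | 2-acetyl derivative of 4 (C10 epimers, keto/enol) | O=C1C(C(C)=O)[C@H](O[Si](C)(C)C(C)(C)C)[C@@H](CO[Si](CC)(CC)CC)O1 | intermediate
6 | 2-acetyl-2-methyl lactone, methyl trans to the O9 silyl ether | O=C1[C@](C)(C(C)=O)[C@H](O[Si](C)(C)C(C)(C)C)[C@@H](CO[Si](CC)(CC)CC)O1 | intermediate
7 | 2-(chloroacetyl)-2-methyl lactone | O=C1[C@](C)(C(=O)CCl)[C@H](O[Si](C)(C)C(C)(C)C)[C@@H](CO[Si](CC)(CC)CC)O1 | intermediate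
8 | chlorohydrin lactone, C1 R | O=C1[C@](C)([C@@H](O)CCl)[C@H](O[Si](C)(C)C(C)(C)C)[C@@H](CO[Si](CC)(CC)CC)O1 | intermediate
9 | chlorohydrin TBS ether lactone, C1 R | O=C1[C@](C)([C@@H](O[Si](C)(C)C(C)(C)C)CCl)[C@H](O[Si](C)(C)C(C)(C)C)[C@@H](CO[Si](CC)(CC)CC)O1 | intermediate
10 | lactol from 9 (C5 epimers) | OC1[C@](C)([C@@H](O[Si](C)(C)C(C)(C)C)CCl)[C@H](O[Si](C)(C)C(C)(C)C)[C@@H](CO[Si](CC)(CC)CC)O1 | intermediate
11 | methyl E-enoate (C3–C5) with free C8 hydroxyl, O9 and O1 as TBS ethers, O7 as TES ether | COC(=O)/C=C/[C@](C)([C@@H](O[Si](C)(C)C(C)(C)C)CCl)[C@H](O[Si](C)(C)C(C)(C)C)[C@H](O)CO[Si](CC)(CC)CC | intermediate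
12 | O8 2-iodoallyl methyl mixed acetal of 11 | COC(=O)/C=C/[C@](C)([C@@H](O[Si](C)(C)C(C)(C)C)CCl)[C@H](O[Si](C)(C)C(C)(C)C)[C@H](OC(OC)C(I)=C)CO[Si](CC)(CC)CC | intermediate
13 | C7 aldehyde | COC(=O)/C=C/[C@](C)([C@@H](O[Si](C)(C)C(C)(C)C)CCl)[C@H](O[Si](C)(C)C(C)(C)C)[C@H](OC(OC)C(I)=C)C=O | intermediate
14 | C6=C7 E-alkenyl pinacolboronate, cascade precursor | COC(=O)/C=C/[C@](C)([C@@H](O[Si](C)(C)C(C)(C)C)CCl)[C@H](O[Si](C)(C)C(C)(C)C)[C@H](OC(OC)C(I)=C)/C=C/B1OC(C)(C)C(C)(C)O1 | intermediate
15 | bicyclic 3-methylene lactol methyl ether, trans-fused to ring B; C6 Bpin equatorial, C5 CH2CO2Me equatorial | C=C1C(OC)O[C@@H]2[C@@H]1[C@H](B3OC(C)(C)C(C)(C)O3)[C@@H](CC(=O)OC)[C@](C)([C@@H](O[Si](C)(C)C(C)(C)C)CCl)[C@@H]2O[Si](C)(C)C(C)(C)C | intermediate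
16 | C6 alcohol, equatorial OH (6-epi) | C=C1C(OC)O[C@@H]2[C@@H]1[C@H](O)[C@@H](CC(=O)OC)[C@](C)([C@@H](O[Si](C)(C)C(C)(C)C)CCl)[C@@H]2O[Si](C)(C)C(C)(C)C | intermediate
17 | C6 ketone | C=C1C(OC)O[C@@H]2[C@@H]1C(=O)[C@@H](CC(=O)OC)[C@](C)([C@@H](O[Si](C)(C)C(C)(C)C)CCl)[C@@H]2O[Si](C)(C)C(C)(C)C | intermediate
18 | tricyclic cis-fused O6–C3 γ-lactone, C6 oxygen axial and syn to the C10 methyl | C=C1C(OC)O[C@@H]2[C@@H]1[C@H]3OC(=O)C[C@H]3[C@](C)([C@@H](O[Si](C)(C)C(C)(C)C)CCl)[C@@H]2O[Si](C)(C)C(C)(C)C | intermediate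
19 | C3 lactol of 18 | C=C1C(OC)O[C@@H]2[C@@H]1[C@H]3OC(O)C[C@H]3[C@](C)([C@@H](O[Si](C)(C)C(C)(C)C)CCl)[C@@H]2O[Si](C)(C)C(C)(C)C | intermediate
20 | bis(methyl acetal) at C12 and C3 | C=C1C(OC)O[C@@H]2[C@@H]1[C@H]3OC(OC)C[C@H]3[C@](C)([C@@H](O[Si](C)(C)C(C)(C)C)CCl)[C@@H]2O[Si](C)(C)C(C)(C)C | intermediate
21 | chlorohydrin diol (O1 and O9 free) | C=C1C(OC)O[C@@H]2[C@@H]1[C@H]3OC(OC)C[C@H]3[C@](C)([C@@H](O)CCl)[C@@H]2O | intermediate
22 | epoxy alcohol, oxirane C1 R, C9 hydroxyl free | C=C1C(OC)O[C@@H]2[C@@H]1[C@H]3OC(OC)C[C@H]3[C@](C)([C@@H]4CO4)[C@@H]2O | intermediate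
23 | C9 angelate, (Z)-2-methylbut-2-enoate | C=C1C(OC)O[C@@H]2[C@@H]1[C@H]3OC(OC)C[C@H]3[C@](C)([C@@H]4CO4)[C@@H]2OC(=O)/C(C)=C\C | intermediate
24 | bis-lactol at C12 and C3 | C=C1C(O)O[C@@H]2[C@@H]1[C@H]3OC(O)C[C@H]3[C@](C)([C@@H]4CO4)[C@@H]2OC(=O)/C(C)=C\C | intermediate
25 | 8,12-α-methylene-γ-lactone with saturated O6–C3 lactol | C=C1C(=O)O[C@@H]2[C@@H]1[C@H]3OC(O)C[C@H]3[C@](C)([C@@H]4CO4)[C@@H]2OC(=O)/C(C)=C\C | intermediate
26 | Mannich base, C4 dimethylaminomethyl aldehyde (C4 epimers), drawn open | C=C1C(=O)O[C@@H]2[C@@H]1[C@@H](O)[C@@H](C(CN(C)C)C=O)[C@](C)([C@@H]1CO1)[C@@H]2OC(=O)/C(C)=C\C | intermediate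
27 | CNP0130022.2, (1R,5R,6S,7S,8R,9S,10R) in the locants used here | C=C1C(=O)O[C@@H]2[C@@H]1[C@@H](O)[C@@H](C(=C)C=O)[C@](C)([C@@H]1CO1)[C@@H]2OC(=O)/C(C)=C\C | target

**Count and risks**

Total steps: 22. Longest linear sequence: 22 steps (fully linear from 1).

Steps most likely to fail:

Step 13 (radical cascade). Hydrogen transfer to the C6 radical may outrun the second ring closure, or facial control at C5 may be poor, so that only ring A forms cleanly. Fallback: from 14, ring A alone is closed with Bu3SnH at higher concentration to give the monocyclic primary boronate F1. F1 is oxidised (H2O2, NaHCO3) to the primary alcohol F2 and then (Dess–Martin periodinane) to the C6 aldehyde F3. SmI2 (THF, MeOH, −78 °C) then forms C5–C6 by ketyl–olefin cyclisation onto the enoate. The route is rejoined at 16; either C6 epimer serves, since ketone 17 follows.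

Step 9 (lactol Wittig). Olefination of the neopentyl lactol may be slow, and the freed C8 hydroxyl may re-close onto the new enoate by oxa-Michael addition. Fallback: from lactone 9, ring opening with Me2AlN(OMe)Me (from AlMe3 and MeNHOMe·HCl) gives the hydroxy Weinreb amide F4. Immediate iodoacetalisation (methoxyallene, N-iodosuccinimide) gives the acetal amide F5, and i-Bu2AlH reduction gives the aldehyde F6. Wittig olefination with Ph3P=CHCO2Me, now with no free hydroxyl present, rejoins the route at 12.

Step 19 (angeloylation). Acylation of the axial, neopentyl C9 hydroxyl may be slow, and the activated angelate may isomerise from Z to E. Fallback: from 22, esterification with 2-[bis(2,2,2-trifluoroethoxy)phosphoryl]propanoic acid (DCC, DMAP) gives the phosphonate ester F7. A Still–Gennari olefination with acetaldehyde (KN(SiMe3)2, 18-crown-6, THF, −78 °C) then builds the Z-trisubstituted enoate on the molecule and rejoins the route at 23.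

**Further compounds**

F1 | step 13 | monocyclic 3-methylene lactol ether with C6H2–Bpin arm and intact enoate | C=C1C(OC)O[C@H]([C@@H]1CB2OC(C)(C)C(C)(C)O2)[C@@H](O[Si](C)(C)C(C)(C)C)[C@@](C)([C@@H](O[Si](C)(C)C(C)(C)C)CCl)/C=C/C(=O)OC
F2 | step 13 | C6 primary alcohol | C=C1C(OC)O[C@H]([C@@H]1CO)[C@@H](O[Si](C)(C)C(C)(C)C)[C@@](C)([C@@H](O[Si](C)(C)C(C)(C)C)CCl)/C=C/C(=O)OC
F3 | step 13 | C6 aldehyde | C=C1C(OC)O[C@H]([C@@H]1C=O)[C@@H](O[Si](C)(C)C(C)(C)C)[C@@](C)([C@@H](O[Si](C)(C)C(C)(C)C)CCl)/C=C/C(=O)OC
F4 | step 9 | C5 Weinreb amide with free C8 hydroxyl | CON(C)C(=O)[C@](C)([C@@H](O[Si](C)(C)C(C)(C)C)CCl)[C@H](O[Si](C)(C)C(C)(C)C)[C@H](O)CO[Si](CC)(CC)CC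
F5 | step 9 | Weinreb amide with O8 2-iodoallyl mixed acetal | CON(C)C(=O)[C@](C)([C@@H](O[Si](C)(C)C(C)(C)C)CCl)[C@H](O[Si](C)(C)C(C)(C)C)[C@H](OC(OC)C(I)=C)CO[Si](CC)(CC)CC
F6 | step 9 | C5 aldehyde with O8 2-iodoallyl mixed acetal | O=C[C@](C)([C@@H](O[Si](C)(C)C(C)(C)C)CCl)[C@H](O[Si](C)(C)C(C)(C)C)[C@H](OC(OC)C(I)=C)CO[Si](CC)(CC)CC
F7 | step 19 | C9 2-[bis(2,2,2-trifluoroethoxy)phosphoryl]propanoate | C=C1C(OC)O[C@@H]2[C@@H]1[C@H]3OC(OC)C[C@H]3[C@](C)([C@@H]4CO4)[C@@H]2OC(=O)C(C)P(=O)(OCC(F)(F)F)OCC(F)(F)F
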